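**Strategy.** In the seven-membered ring (azulene numbering) the ester-bearing carbon C4 and the methylene C5 lie between the ring-fusion carbon C3a and the alkene carbon C6, so that the C4 oxygen is β,γ to the C6=C7 double bond: the signature of a homologated α,β-unsaturated acyl group. The key step photolyses a (Z)-α-methyl enoyl diazomethane tethered to a regiodefined cyclopentenyl silyl enol ether. Wolff rearrangement moves C6 from the carbonyl carbon to the diazo carbon (C5–C6), and the vinylketene acylates C3a (C3a–C4), closing the cycloheptene with the alkene in place. The C8a quaternary centre, set by copper-catalysed asymmetric conjugate addition, then relays C3a, C3 and C4.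

Key step: step 7

Remark: atom numbers are the azulene numbers of the bicyclic core (C3 carries OH and isopropyl, C3a is the ring-fusion CH, C4 carries the ester oxygen, C5 is the ring CH2, C6 carries the vinylic methyl, C8a is the quaternary ring-fusion carbon). TIPS = Si(i-Pr)3.

Step 1
Reactants: 1 3-ethoxycyclopent-2-en-1-one; 2 methyl bromoacetate
Product: 4 methyl 2-(3-oxocyclopent-1-en-1-yl)acetate, via hydroxy enol ether 3 (not isolated)
Conditions: Zn, THF, 40 °C; then 1 M HCl, 0 °C
Reagents that add atoms: water O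
Why: Reformatsky 1,2-addition of the zinc ester enolate to the vinylogous ester carbonyl, followed by acid-promoted hydrolysis with loss of ethanol (Stork–Danheiser transposition), should place the acetate side chain on the β-carbon of the new enone; no stereocentre remains.

Step 2
Reactants: 4 methyl 2-(3-oxocyclopent-1-en-1-yl)acetate
Product: 6 methyl 2-[(1R)-1-methyl-3-(triisopropylsilyloxy)cyclopent-2-en-1-yl]acetate, via aluminium enolate 5 (not isolated)
Conditions: Me3Al, Cu(OTf)2 (5 mol%), chiral phosphoramidite ligand (10 mol%), Et2O, −30 °C; then i-Pr3SiOTf, THF, −30 to 0 °C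
Reagents that add atoms: trimethylaluminium C[Al](C)C; triisopropylsilyl trifluoromethanesulfonate CC(C)[Si](OS(=O)(=O)C(F)(F)F)(C(C)C)C(C)C
Why: Copper-catalysed asymmetric conjugate addition of the methyl group, with the ligand antipode chosen to give the (R)-quaternary carbon (later C8a), and O-silylation of the aluminium enolate should fix the enol double bond regiospecifically on the side of the new quaternary centre.

Step 3
Reactants: 6 methyl 2-[(1R)-1-methyl-3-(triisopropylsilyloxy)cyclopent-2-en-1-yl]acetate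
Product: 7 2-[(1R)-1-methyl-3-(triisopropylsilyloxy)cyclopent-2-en-1-yl]acetaldehyde
Conditions: i-Bu2AlH (1.1 equiv), CH2Cl2, −78 °C; aqueous Rochelle salt
Reagents that add atoms: none
Why: Partial reduction of the methyl ester should stop at the tetrahedral aluminium hemiacetal at −78 °C and release the aldehyde on work-up, while the silyl enol ether is inert to the hydride.

Step 4
Reactants: 7 2-[(1R)-1-methyl-3-(triisopropylsilyloxy)cyclopent-2-en-1-yl]acetaldehyde; 8 ethyl 2-[bis(2,2,2-trifluoroethoxy)phosphoryl]propanoate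
Product: 9 ethyl (2Z)-2-methyl-4-[(1R)-1-methyl-3-(triisopropylsilyloxy)cyclopent-2-en-1-yl]but-2-enoate
Conditions: KN(SiMe3)2, 18-crown-6, THF, −78 °C
Reagents that add atoms: none
Why: The Still–Gennari variant of the Horner–Wadsworth–Emmons olefination (electron-poor phosphonate, dissociated potassium counter-ion) should give the (Z)-trisubstituted enoate, with the ester cis to the ring-bearing CH2 as the later ring closure requires.

Step 5
Reactants: 9 ethyl (2Z)-2-methyl-4-[(1R)-1-methyl-3-(triisopropylsilyloxy)cyclopent-2-en-1-yl]but-2-enoate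
Product: 10 (2Z)-2-methyl-4-[(1R)-1-methyl-3-(triisopropylsilyloxy)cyclopent-2-en-1-yl]but-2-enoic acid
Conditions: LiOH·H2O, THF/MeOH/H2O, 25 °C; then aqueous HCl to pH 4, 0 °C
Reagents that add atoms: lithium hydroxide [Li+].[OH-]
Why: Saponification of the ethyl ester should proceed while the hindered triisopropylsilyl enol ether survives hydroxide and a brief cold work-up at pH 4.

Step 6
Reactants: 10 (2Z)-2-methyl-4-[(1R)-1-methyl-3-(triisopropylsilyloxy)cyclopent-2-en-1-yl]but-2-enoic acid
Product: 12 (3Z)-1-diazo-3-methyl-5-[(1R)-1-methyl-3-(triisopropylsilyloxy)cyclopent-2-en-1-yl]pent-3-en-2-one, via mixed anhydride 11 (not isolated)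
Conditions: i-BuOCOCl, N-methylmorpholine, THF, −20 °C; then CH2N2, Et2O, 0 °C
Reagents that add atoms: diazomethane C=[N+]=[N-]
Why: Acylation of diazomethane by the mixed carbonic anhydride (first stage of an Arndt–Eistert sequence) avoids the chloride-mediated Z to E isomerisation known for angelate-type acid chlorides, and the trisubstituted enone should be a poor dipolarophile toward diazomethane.

Step 7
Reactants: 12 (3Z)-1-diazo-3-methyl-5-[(1R)-1-methyl-3-(triisopropylsilyloxy)cyclopent-2-en-1-yl]pent-3-en-2-one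
Product: 16 (3aS,8aR)-6,8a-dimethyl-4-(triisopropylsilyloxy)-1,2,8,8a-tetrahydroazulen-3(3aH)-one, via vinylketene 13 (not isolated), via cis-fused ketone 14 (not isolated), via potassium enolate 15 (not isolated)
Conditions: hν (medium-pressure Hg lamp, Pyrex filter), toluene (0.005 M), 25 °C, then 60 °C; then t-BuOK, THF, 0 °C; then AcOH, −78 °C
Reagents that add atoms: none
Why: Light expels N2 from the diazoketone with concerted 1,2-shift of the (Z)-alkenyl group from the carbonyl carbon to the diazo carbon (Wolff rearrangement; C5–C6 forms with the C6=C7 alkene kept in position and geometry), and the central carbon of the resulting vinylketene 13 is attacked by the β-carbon of the tethered silyl enol ether with transfer of the silyl group from O3 to O4 (C3a–C4 forms), giving dienol ether 14. The closest known reactions are the photochemical Wolff generation of vinylketenes from α'-diazo enones with capture by siloxy- and alkoxy-substituted π-nucleophiles, and the C-acylation (or [2+2] cycloaddition and ring opening) of silyl enol ethers by ketenes. The cycloheptene closes by attack on the sp carbon of the ketene, exo with respect to its C=O and with the ketene CH (C5) left in the ring (7-exo-dig), and the tether can reach only C3a, so the enol regiochemistry fixed in step 2 decides the site. The closure must place C4 syn to the tether (cis-fused 14), so C3a is reset in the same flask: t-BuOK forms the extended enolate 15 and kinetic protonation at C3a should occur anti to the pseudo-axial C8a methyl group, which sets the trans ring fusion (3aS). The step needs the Z enone geometry (from step 4, retained in the 1,2-shift), Wolff rearrangement rather than carbene addition to the enol ether (favoured by direct irradiation) and ketene capture rather than dimerisation (high dilution).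

Step 8
Reactants: 16 (3aS,8aR)-6,8a-dimethyl-4-(triisopropylsilyloxy)-1,2,8,8a-tetrahydroazulen-3(3aH)-one (used without chromatography)
Product: 18 (3R,3aR,8aR)-3-hydroxy-6,8a-dimethyl-3-(propan-2-yl)-2,3,3a,5,8,8a-hexahydroazulen-4(1H)-one, via tertiary carbinol 17 (not isolated)
Conditions: i-PrLi, CeCl3, THF, −78 °C; then AcOH; then Bu4NF/AcOH (1:1), THF, −78 to −20 °C
Reagents that add atoms: isopropyllithium [Li]C(C)C
Why: Organocerium 1,2-addition to the C3 ketone should occur on the α-face, anti to both the C8a methyl group and the C3a–C4 bond (C3: OH β, isopropyl α), and buffered fluoride desilylation of the dienol ether with kinetic α-protonation at C5 should release the C4 ketone without moving the C6=C7 alkene or disturbing C3a.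

Step 9
Reactants: 18 (3R,3aR,8aR)-3-hydroxy-6,8a-dimethyl-3-(propan-2-yl)-2,3,3a,5,8,8a-hexahydroazulen-4(1H)-one
Product: 19 (3R,3aS,4S,8aR)-6,8a-dimethyl-3-(propan-2-yl)-1,2,3,3a,4,5,8,8a-octahydroazulene-3,4-diol (jaeschkeanadiol)
Conditions: Me4NBH(OAc)3, MeCN/AcOH (1:1), −20 °C
Reagents that add atoms: none
Why: In the Evans–Saksena hydroxyl-directed reduction the acetoxyborohydride exchanges onto the β-oriented C3 hydroxyl and delivers hydride intramolecularly to the β-face of the C4 carbonyl, which should give the anti-1,3-diol with the C4 oxygen α (4S), against the face an external hydride would prefer.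

Step 10
Reactants: 19 jaeschkeanadiol; 20 4-acetoxy-3-methoxybenzoic acid
Product: 21 (3R,3aS,4S,8aR)-3-hydroxy-6,8a-dimethyl-3-(propan-2-yl)-1,2,3,3a,4,5,8,8a-octahydroazulen-4-yl 4-acetoxy-3-methoxybenzoate
Conditions: DCC, DMAP, CH2Cl2, 25 °C
Reagents that add atoms: none
Why: Steglich esterification should acylate the secondary C4 hydroxyl only, because the tertiary C3 hydroxyl is too hindered to react with the acylpyridinium intermediate.

Step 11
Reactants: 21 (3R,3aS,4S,8aR)-3-hydroxy-6,8a-dimethyl-3-(propan-2-yl)-1,2,3,3a,4,5,8,8a-octahydroazulen-4-yl 4-acetoxy-3-methoxybenzoate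
Product: 22 teferin, (3R,3aS,4S,8aR)-3-hydroxy-6,8a-dimethyl-3-(propan-2-yl)-1,2,3,3a,4,5,8,8a-octahydroazulen-4-yl 4-hydroxy-3-methoxybenzoate
Conditions: K2CO3 (0.2 equiv), MeOH, 0 °C
Reagents that add atoms: none
Why: Base-catalysed transesterification should remove the phenolic acetate selectively, since aryl acetates undergo methanolysis far faster than the hindered aroyl ester of the secondary alcohol.

**Compound list**

1 | 3-ethoxycyclopent-2-en-1-one | CCOC1=CC(=O)CC1 | starting material
2 | methyl bromoacetate | COC(=O)CBr | starting material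
3 | methyl 2-(3-ethoxy-1-hydroxycyclopent-2-en-1-yl)acetate (racemic) | CCOC1=CC(O)(CC(=O)OC)CC1 | intermediate
4 | methyl 2-(3-oxocyclopent-1-en-1-yl)acetate | COC(=O)CC1=CC(=O)CC1 | intermediate
5 | dimethylaluminium enolate of methyl 2-(1-methyl-3-oxocyclopentyl)acetate | COC(=O)C[C@@]1(C)CCC(O[Al](C)C)=C1 | intermediate
6 | methyl 2-[(1R)-1-methyl-3-(triisopropylsilyloxy)cyclopent-2-en-1-yl]acetate | COC(=O)C[C@@]1(C)CCC(O[Si](C(C)C)(C(C)C)C(C)C)=C1 | intermediate
7 | 2-[(1R)-1-methyl-3-(triisopropylsilyloxy)cyclopent-2-en-1-yl]acetaldehyde | O=CC[C@@]1(C)CCC(O[Si](C(C)C)(C(C)C)C(C)C)=C1 | intermediate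
8 | ethyl 2-[bis(2,2,2-trifluoroethoxy)phosphoryl]propanoate | CCOC(=O)C(C)P(=O)(OCC(F)(F)F)OCC(F)(F)F | starting material
9 | ethyl (2Z)-2-methyl-4-[(1R)-1-methyl-3-(triisopropylsilyloxy)cyclopent-2-en-1-yl]but-2-enoate | CCOC(=O)/C(C)=C\C[C@@]1(C)CCC(O[Si](C(C)C)(C(C)C)C(C)C)=C1 | intermediate
10 | (2Z)-2-methyl-4-[(1R)-1-methyl-3-(triisopropylsilyloxy)cyclopent-2-en-1-yl]but-2-enoic acid | OC(=O)/C(C)=C\C[C@@]1(C)CCC(O[Si](C(C)C)(C(C)C)C(C)C)=C1 | intermediate
11 | isobutyl carbonic anhydride of acid 10 | CC(C)COC(=O)OC(=O)/C(C)=C\C[C@@]1(C)CCC(O[Si](C(C)C)(C(C)C)C(C)C)=C1 | intermediate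
12 | (3Z)-1-diazo-3-methyl-5-[(1R)-1-methyl-3-(triisopropylsilyloxy)cyclopent-2-en-1-yl]pent-3-en-2-one | [N-]=[N+]=CC(=O)/C(C)=C\C[C@@]1(C)CCC(O[Si](C(C)C)(C(C)C)C(C)C)=C1 | intermediate
13 | (3Z)-3-methyl-5-[(1R)-1-methyl-3-(triisopropylsilyloxy)cyclopent-2-en-1-yl]penta-1,3-dien-1-one | O=C=C/C(C)=C\C[C@@]1(C)CCC(O[Si](C(C)C)(C(C)C)C(C)C)=C1 | intermediate
14 | (3aR,8aR)-6,8a-dimethyl-4-(triisopropylsilyloxy)-1,2,8,8a-tetrahydroazulen-3(3aH)-one (cis-fused) | CC(C)[Si](C(C)C)(C(C)C)OC1=CC(C)=CC[C@@]2(C)CCC(=O)[C@@H]12 | intermediate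
15 | potassium (8aR)-6,8a-dimethyl-4-(triisopropylsilyloxy)-1,2,8,8a-tetrahydroazulen-3-olate | [K+].[O-]C1=C2C(O[Si](C(C)C)(C(C)C)C(C)C)=CC(C)=CC[C@@]2(C)CC1 | intermediate
16 | (3aS,8aR)-6,8a-dimethyl-4-(triisopropylsilyloxy)-1,2,8,8a-tetrahydroazulen-3(3aH)-one (trans-fused) | CC(C)[Si](C(C)C)(C(C)C)OC1=CC(C)=CC[C@@]2(C)CCC(=O)[C@H]12 | intermediate
17 | (3R,3aR,8aR)-6,8a-dimethyl-3-(propan-2-yl)-4-(triisopropylsilyloxy)-1,2,3,3a,8,8a-hexahydroazulen-3-ol | CC(C)[Si](C(C)C)(C(C)C)OC1=CC(C)=CC[C@@]2(C)CC[C@@](O)(C(C)C)[C@H]12 | intermediate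
18 | (3R,3aR,8aR)-3-hydroxy-6,8a-dimethyl-3-(propan-2-yl)-2,3,3a,5,8,8a-hexahydroazulen-4(1H)-one | CC1=CC[C@@]2(C)CC[C@@](O)(C(C)C)[C@@H]2C(=O)C1 | intermediate
19 | (3R,3aS,4S,8aR)-6,8a-dimethyl-3-(propan-2-yl)-1,2,3,3a,4,5,8,8a-octahydroazulene-3,4-diol (jaeschkeanadiol) | O[C@H]1CC(C)=CC[C@@]2(C)CC[C@@](O)(C(C)C)[C@H]12 | intermediate
20 | 4-acetoxy-3-methoxybenzoic acid | COc1cc(C(=O)O)ccc1OC(C)=O | starting material
21 | (3R,3aS,4S,8aR)-3-hydroxy-6,8a-dimethyl-3-(propan-2-yl)-1,2,3,3a,4,5,8,8a-octahydroazulen-4-yl 4-acetoxy-3-methoxybenzoate | COc1cc(C(=O)O[C@H]2CC(C)=CC[C@@]3(C)CC[C@@](O)(C(C)C)[C@H]23)ccc1OC(C)=O | intermediate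
22 | teferin, (3R,3aS,4S,8aR)-3-hydroxy-6,8a-dimethyl-3-(propan-2-yl)-1,2,3,3a,4,5,8,8a-octahydroazulen-4-yl 4-hydroxy-3-methoxybenzoate | COc1cc(C(=O)O[C@H]2CC(C)=CC[C@@]3(C)CC[C@@](O)(C(C)C)[C@H]23)ccc1O | target

**Step count.** Total: 11 steps. Longest linear sequence: 11 steps (1 to 22); compounds 2, 8 and 20 are purchased and enter directly.

**Steps most likely to fail, with fallbacks**

Step 7. The ketene may be lost to dimerisation or to a 1,5-hydrogen shift before the silyl enol ether captures it. The diazo enone may also isomerise to the E isomer under irradiation, so that no ring can close. Fallback, setting out from 12 and returning to the route at 16: the rearrangement and the ring closure are separated. Wolff rearrangement of 12 in aqueous THF with PhCO2Ag and Et3N (Arndt–Eistert homologation) gives (3Z)-3-methyl-5-[(1R)-1-methyl-3-(triisopropylsilyloxy)cyclopent-2-en-1-yl]pent-3-enoic acid F1. 1-Chloro-N,N,2-trimethylprop-1-en-1-amine converts it under neutral conditions into the acid chloride F2. TiCl4 in CH2Cl2 at −78 °C then effects intramolecular Mukaiyama-type C-acylation of the silyl enol ether, with no free ketene, to give the enolised β-diketone F3 after loss of the silyl group. Silylation with i-Pr3SiOTf and Et3N at the seven-ring oxygen gives the vinylogous ester F4. Deconjugative protonation (t-BuOK, then AcOH at −78 °C, through enolate 15) leads to 16.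

Step 8. The basic isopropyl reagent may deprotonate the acidic C3a–H of 16 instead of adding, and protonation at C3a in step 7 may have favoured the cis ring fusion, which would also misdirect the addition at C3. Fallback, setting out from 16 and returning at 18: 16 (either C3a epimer) is isomerised with catalytic Et3N to the conjugated vinylogous ester F4, which has no C3a stereocentre and no acidic C3a–H. i-PrLi with CeCl3 then adds to its C3 carbonyl anti to the axial C8a methyl group to give the carbinol F5. Buffered Bu4NF/AcOH releases the β-hydroxy ketone, and the C3a epimers are left to equilibrate in the acetate buffer toward trans-fused 18. In that isomer the C3 hydroxyl can hydrogen-bond to the C4 carbonyl and the isopropyl group is anti to C4.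

Step 5. Hydroxide may attack the silicon of the enol ether before it saponifies the hindered (Z)-enoate, and the acylation of diazomethane in step 6 may be accompanied by dipolar cycloaddition to the enone. Fallback, setting out from 9 and returning at 12, bypassing 10 and 11: Me(MeO)NH·HCl with i-PrMgCl converts 9 into the N-methoxy-N-methylamide F6. MeMgBr gives the (Z)-methyl ketone F7. Detrifluoroacetylative diazo transfer (LiN(SiMe3)2 and CF3CO2CH2CF3 at −78 °C to the trifluoroacetyl ketone F8; then MsN3, Et3N, H2O, MeCN) gives diazoketone 12.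

**Further compounds**

F1 | step 7 | (3Z)-3-methyl-5-[(1R)-1-methyl-3-(triisopropylsilyloxy)cyclopent-2-en-1-yl]pent-3-enoic acid | OC(=O)C/C(C)=C\C[C@@]1(C)CCC(O[Si](C(C)C)(C(C)C)C(C)C)=C1
F2 | step 7 | (3Z)-3-methyl-5-[(1R)-1-methyl-3-(triisopropylsilyloxy)cyclopent-2-en-1-yl]pent-3-enoyl chloride | ClC(=O)C/C(C)=C\C[C@@]1(C)CCC(O[Si](C(C)C)(C(C)C)C(C)C)=C1
F3 | step 7 | (8aR)-4-hydroxy-6,8a-dimethyl-2,5,8,8a-tetrahydroazulen-3(1H)-one | OC1=C2C(=O)CC[C@]2(C)CC=C(C)C1
F4 | step 7 | (8aR)-6,8a-dimethyl-4-(triisopropylsilyloxy)-2,5,8,8a-tetrahydroazulen-3(1H)-one | CC(C)[Si](C(C)C)(C(C)C)OC1=C2C(=O)CC[C@]2(C)CC=C(C)C1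
F5 | step 8 | (3R,8aR)-6,8a-dimethyl-3-(propan-2-yl)-4-(triisopropylsilyloxy)-1,2,3,5,8,8a-hexahydroazulen-3-ol | CC(C)[Si](C(C)C)(C(C)C)OC1=C2[C@](O)(C(C)C)CC[C@]2(C)CC=C(C)C1
F6 | step 5 | (2Z)-N-methoxy-N,2-dimethyl-4-[(1R)-1-methyl-3-(triisopropylsilyloxy)cyclopent-2-en-1-yl]but-2-enamide | CON(C)C(=O)/C(C)=C\C[C@@]1(C)CCC(O[Si](C(C)C)(C(C)C)C(C)C)=C1
F7 | step 5 | (3Z)-3-methyl-5-[(1R)-1-methyl-3-(triisopropylsilyloxy)cyclopent-2-en-1-yl]pent-3-en-2-one | CC(=O)/C(C)=C\C[C@@]1(C)CCC(O[Si](C(C)C)(C(C)C)C(C)C)=C1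
F8 | step 5 | (5Z)-1,1,1-trifluoro-5-methyl-7-[(1R)-1-methyl-3-(triisopropylsilyloxy)cyclopent-2-en-1-yl]hept-5-ene-2,4-dione | FC(F)(F)C(=O)CC(=O)/C(C)=C\C[C@@]1(C)CCC(O[Si](C(C)C)(C(C)C)C(C)C)=C1
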